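**Retrosynthetic overview**

- The strategy rests on ring D, the 3,5-dihydroxyphenyl ring: a 5-substituted resorcinol whose C5 is joined through the E-CH=CH unit to C5 of ring B (the 2-hydroxy-3-methoxyphenyl ring on stereocentre C1). This is the oxygen pattern of a cinnamoyl-terminated 2,4,6-triketone, so ring D is folded last from that chain, carried in masked form as a 2-methyl-4-pyranone.
- The styrylpyranone comes from the (S)-triarylethane aldehyde and 2,6-dimethyl-4-pyranone by vinylogous aldol condensation, which also fixes the E-alkene.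
- The C1–ring B bond comes from a stereoretentive Suzuki–Miyaura coupling of an (S)-benzylic boronic ester with a 5-iodovanillin-derived iodide.
- C1, the C1–ring C bond and the CH2–ring A bond come from one enantioselective conjunctive coupling of a ring C Grignard reagent, vinylboronic ester and a ring A bromide.
- Rings A, B and C are bought; the only ring formed is ring D (step 9); four methoxymethyl (MOM) ethers leave in the last step.

Key step: step 9

Assumption: the (Rp,Rp) antipode of the Mandyphos ligand, (Rp,Rp)-1,1'-bis[bis(4-methoxy-3,5-dimethylphenyl)phosphino]-2,2'-bis[(S)-α-(dimethylamino)benzyl]ferrocene, is taken as the one that delivers the (S)-boronic ester 8; if the sense of induction is the opposite, the (Sp,Sp) antipode is used in step 3 and nothing else changes.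

Remark: the aldehyde of ring B is carried as a 1,3-dioxolane through the silver-promoted coupling, because Ag2O can oxidise aryl aldehydes.

**Route**

Step 1
Reactants: 1 4-bromoresorcinol
Product: 2 1-bromo-2,4-bis(methoxymethoxy)benzene
Conditions: NaH (2.3 equiv), MOMCl (2.4 equiv), DMF, 0 °C → rt
Reagents that add atoms: chloromethyl methyl ether (MOMCl), COCCl
Why: Williamson-type O-alkylation of both phenoxides with the reactive α-chloro ether should give the bis-MOM ether, which is stable to the organometallic and basic steps that follow.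

Step 2
Reactants: 3 4-bromo-2-methoxyphenol
Product: 4 4-bromo-2-methoxy-1-(methoxymethoxy)benzene
Conditions: NaH (1.2 equiv), MOMCl (1.2 equiv), DMF, 0 °C → rt
Reagents that add atoms: chloromethyl methyl ether (MOMCl), COCCl
Why: The same phenoxide O-alkylation (MOM protection) masks the ring C phenol so that the bromide can be turned into a Grignard reagent.

Step 3
Reactants: 4 4-bromo-2-methoxy-1-(methoxymethoxy)benzene; 5 4,4,5,5-tetramethyl-2-vinyl-1,3,2-dioxaborolane; 2 1-bromo-2,4-bis(methoxymethoxy)benzene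
Product: 8 2-[(1S)-2-[2,4-bis(methoxymethoxy)phenyl]-1-[3-methoxy-4-(methoxymethoxy)phenyl]ethyl]-4,4,5,5-tetramethyl-1,3,2-dioxaborolane, via arylmagnesium bromide 6 (not isolated), via vinylboron ate complex 7 (not isolated)
Conditions: i) Mg turnings, THF, 45 °C; ii) 5, NaOTf (3 equiv), THF, 0 °C → rt; iii) 2, Pd(OAc)2 (2 mol %), (Rp,Rp)-Mandyphos ligand (2.4 mol %), THF, 60 °C
Reagents that add atoms: none
Why: In this enantioselective palladium-catalysed conjunctive cross-coupling, the arylpalladium bromide formed from 2 and zerovalent palladium binds the vinyl group of ate complex 7 and triggers 1,2-migration of the ring C aryl group from boron to the α-carbon, reductive elimination then joins the β-carbon to ring A, and the chiral bisphosphine decides which alkene face palladium binds and so sets C1 as S, with NaOTf serving as Grignard activator and halide scavenger.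

Step 4
Reactants: 9 5-iodovanillin (4-hydroxy-3-iodo-5-methoxybenzaldehyde)
Product: 10 4-(1,3-dioxolan-2-yl)-2-iodo-6-methoxyphenol
Conditions: ethylene glycol (5 equiv), p-TsOH·H2O (2 mol %), toluene, reflux, Dean–Stark trap
Reagents that add atoms: ethylene glycol, OCCO
Why: Acid-catalysed acetalisation driven by azeotropic removal of water should mask the aldehyde, and it is done before MOM protection because an aryl MOM ether would not survive these acidic conditions.

Step 5
Reactants: 10 4-(1,3-dioxolan-2-yl)-2-iodo-6-methoxyphenol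
Product: 11 2-[3-iodo-5-methoxy-4-(methoxymethoxy)phenyl]-1,3-dioxolane
Conditions: NaH (1.2 equiv), MOMCl (1.2 equiv), THF/DMF, 0 °C → rt
Reagents that add atoms: chloromethyl methyl ether (MOMCl), COCCl
Why: Phenoxide O-alkylation (MOM protection) under basic conditions leaves the acid-labile dioxolane and the aryl iodide untouched.

Step 6
Reactants: 8 the (S)-benzylic pinacol boronic ester; 11 2-[3-iodo-5-methoxy-4-(methoxymethoxy)phenyl]-1,3-dioxolane
Product: 12 2-[3-[(1S)-2-[2,4-bis(methoxymethoxy)phenyl]-1-[3-methoxy-4-(methoxymethoxy)phenyl]ethyl]-5-methoxy-4-(methoxymethoxy)phenyl]-1,3-dioxolane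
Conditions: Pd2(dba)3 (4 mol %), PPh3 (64 mol %), Ag2O (1.5 equiv), DME, 85 °C, dark
Reagents that add atoms: none
Why: The Ag2O-promoted Suzuki–Miyaura coupling of secondary benzylic pinacol boronic esters with aryl iodides, a reaction type shown on 1,2-diarylethyl boronic esters, transmetalates with retention at carbon while the large excess of PPh3 suppresses β-hydride elimination, so the C–B configuration of 8 is carried over into the C1–ring B bond and no new stereocentre is set.

Step 7
Reactants: 12 the (S)-triarylethane dioxolane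
Product: 13 3-[(1S)-2-[2,4-bis(methoxymethoxy)phenyl]-1-[3-methoxy-4-(methoxymethoxy)phenyl]ethyl]-5-methoxy-4-(methoxymethoxy)benzaldehyde
Conditions: PPTS (0.2 equiv), acetone/H2O (9:1), 50 °C
Reagents that add atoms: water, O
Why: Mild acid-catalysed acetal hydrolysis should free the aldehyde, since the dioxolane of an electron-rich benzaldehyde ionises far more readily than an aryl MOM ether under pyridinium catalysis.

Step 8
Reactants: 13 the (S)-triarylethane aldehyde; 14 2,6-dimethyl-4H-pyran-4-one (4 equiv)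
Product: 15 2-methyl-6-[(E)-2-[3-[(1S)-2-[2,4-bis(methoxymethoxy)phenyl]-1-[3-methoxy-4-(methoxymethoxy)phenyl]ethyl]-5-methoxy-4-(methoxymethoxy)phenyl]ethenyl]-4H-pyran-4-one
Conditions: NaOEt (0.5 equiv), EtOH, 50 °C
Reagents that add atoms: none
Why: Vinylogous aldol condensation of the acidic 2-methyl group of the pyranone with the non-enolisable aldehyde, followed by E1cB loss of one molecule of water, should give the conjugated E-alkene, the excess of 14 holding back a second condensation at the other methyl group.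

Step 9
Reactants: 15 the 2-methyl-6-styryl-4-pyranone
Product: 17 5-[(E)-2-[3-[(1S)-2-[2,4-bis(methoxymethoxy)phenyl]-1-[3-methoxy-4-(methoxymethoxy)phenyl]ethyl]-5-methoxy-4-(methoxymethoxy)phenyl]ethenyl]benzene-1,3-diol, via styryl triketone 16 (not isolated)
Conditions: Ba(OH)2·8H2O (8 equiv), degassed 1,4-dioxane/H2O (1:1), 95 °C, Ar; then aq. NaH2PO4 to pH 6
Reagents that add atoms: water, O
Why: Hydroxide attacks an oxygen-bearing ring carbon of the pyranone (C2 or C6) and the ring opens to the barium enolate of triketone 16, in which the carbanion of the terminal methyl group adds to the carbonyl carbon next to the alkene, and loss of water with two enolisations leaves the resorcinol and the single new C–C bond of ring D. The closest known reaction is the conversion of 2,6-dimethyl-4-pyranone into orcinol through heptane-2,4,6-trione by the same base, and the aldol aromatisation of cinnamoyl poly-β-ketones to stilbenes; the styryl group on the pyranone is the extension made here. Ring D closes by a 6-(enolendo)-exo-trig aldol addition, no stereocentre is formed, and C1, a non-acidic diarylmethine, is not touched. The step needs 1,2-addition to the enone carbonyl in preference to the 6-endo conjugate addition of the central methylene to the styryl β-carbon, to retro-aldol loss of aldehyde 13 and to reclosure to the pyranone; the conjugate adduct and the pyranone stay in equilibrium with 16 in hot base whereas aromatisation cannot reverse, so the mixture should drain into 17. The MOM ether on the ring B oxygen para to the alkene stops a phenoxide from deactivating the ketone, and the four MOM ethers and the E-alkene set in step 8 are stable to aqueous base.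

Step 10
Reactants: 17 the tetra-MOM stilbene resorcinol
Product: 18 4-[(2S)-2-[5-[(E)-2-(3,5-dihydroxyphenyl)ethenyl]-2-hydroxy-3-methoxyphenyl]-2-(4-hydroxy-3-methoxyphenyl)ethyl]benzene-1,3-diol (CNP0254096.1)
Conditions: 3 M aq. HCl, MeOH, 45 °C, Ar
Reagents that add atoms: none
Why: Acid-catalysed methanolysis of the four aryl methoxymethyl acetals should free the phenols of rings A, B and C, the formaldehyde unit being carried off by methanol as dimethoxymethane, while the C1 stereocentre and the E-alkene are not involved.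

**Compound list**

1 | 4-bromoresorcinol (4-bromobenzene-1,3-diol) | Oc1ccc(Br)c(O)c1 | starting material
2 | 1-bromo-2,4-bis(methoxymethoxy)benzene | COCOc1ccc(Br)c(OCOC)c1 | intermediate
3 | 4-bromo-2-methoxyphenol | COc1cc(Br)ccc1O | starting material
4 | 4-bromo-2-methoxy-1-(methoxymethoxy)benzene | COCOc1ccc(Br)cc1OC | intermediate
5 | 4,4,5,5-tetramethyl-2-vinyl-1,3,2-dioxaborolane (vinylboronic acid pinacol ester) | C=CB1OC(C)(C)C(C)(C)O1 | starting material
6 | [3-methoxy-4-(methoxymethoxy)phenyl]magnesium bromide | COCOc1ccc([Mg]Br)cc1OC | intermediate (not isolated)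
7 | bromomagnesium [3-methoxy-4-(methoxymethoxy)phenyl](pinacolato)(vinyl)borate | C=C[B-]1(OC(C)(C)C(C)(C)O1)c1ccc(OCOC)c(OC)c1.[Mg+]Br | intermediate (not isolated)
8 | 2-[(1S)-2-[2,4-bis(methoxymethoxy)phenyl]-1-[3-methoxy-4-(methoxymethoxy)phenyl]ethyl]-4,4,5,5-tetramethyl-1,3,2-dioxaborolane | COc1cc([C@H](Cc2ccc(OCOC)cc2OCOC)B2OC(C)(C)C(C)(C)O2)ccc1OCOC | intermediate
9 | 5-iodovanillin (4-hydroxy-3-iodo-5-methoxybenzaldehyde) | COc1cc(C=O)cc(I)c1O | starting material
10 | 4-(1,3-dioxolan-2-yl)-2-iodo-6-methoxyphenol | COc1cc(C2OCCO2)cc(I)c1O | intermediate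
11 | 2-[3-iodo-5-methoxy-4-(methoxymethoxy)phenyl]-1,3-dioxolane | COCOc1c(I)cc(C2OCCO2)cc1OC | intermediate
12 | 2-[3-[(1S)-2-[2,4-bis(methoxymethoxy)phenyl]-1-[3-methoxy-4-(methoxymethoxy)phenyl]ethyl]-5-methoxy-4-(methoxymethoxy)phenyl]-1,3-dioxolane | COc1cc([C@H](Cc2ccc(OCOC)cc2OCOC)c2cc(C3OCCO3)cc(OC)c2OCOC)ccc1OCOC | intermediate
13 | 3-[(1S)-2-[2,4-bis(methoxymethoxy)phenyl]-1-[3-methoxy-4-(methoxymethoxy)phenyl]ethyl]-5-methoxy-4-(methoxymethoxy)benzaldehyde | COc1cc([C@H](Cc2ccc(OCOC)cc2OCOC)c2cc(C=O)cc(OC)c2OCOC)ccc1OCOC | intermediate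
14 | 2,6-dimethyl-4H-pyran-4-one | Cc1cc(=O)cc(C)o1 | starting material
15 | 2-methyl-6-[(E)-2-[3-[(1S)-2-[2,4-bis(methoxymethoxy)phenyl]-1-[3-methoxy-4-(methoxymethoxy)phenyl]ethyl]-5-methoxy-4-(methoxymethoxy)phenyl]ethenyl]-4H-pyran-4-one | COc1cc([C@H](Cc2ccc(OCOC)cc2OCOC)c2cc(/C=C/c3cc(=O)cc(C)o3)cc(OC)c2OCOC)ccc1OCOC | intermediate
16 | (E)-8-[3-[(1S)-2-[2,4-bis(methoxymethoxy)phenyl]-1-[3-methoxy-4-(methoxymethoxy)phenyl]ethyl]-5-methoxy-4-(methoxymethoxy)phenyl]oct-7-ene-2,4,6-trione (drawn as the triketo form, present as its barium enolate) | COc1cc([C@H](Cc2ccc(OCOC)cc2OCOC)c2cc(/C=C/C(=O)CC(=O)CC(C)=O)cc(OC)c2OCOC)ccc1OCOC | intermediate (not isolated)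
17 | 5-[(E)-2-[3-[(1S)-2-[2,4-bis(methoxymethoxy)phenyl]-1-[3-methoxy-4-(methoxymethoxy)phenyl]ethyl]-5-methoxy-4-(methoxymethoxy)phenyl]ethenyl]benzene-1,3-diol | COc1cc([C@H](Cc2ccc(OCOC)cc2OCOC)c2cc(/C=C/c3cc(O)cc(O)c3)cc(OC)c2OCOC)ccc1OCOC | intermediate
18 | 4-[(2S)-2-[5-[(E)-2-(3,5-dihydroxyphenyl)ethenyl]-2-hydroxy-3-methoxyphenyl]-2-(4-hydroxy-3-methoxyphenyl)ethyl]benzene-1,3-diol | COc1cc([C@H](Cc2ccc(O)cc2O)c2cc(/C=C/c3cc(O)cc(O)c3)cc(OC)c2O)ccc1O | target

**Step count**

Total: 10 steps. Longest linear sequence: 7 steps (steps 2, 3, 6, 7, 8, 9, 10).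

**Steps most likely to fail**

1. Step 9 (ring D folding). Water may add to the styryl double bond of 15 or 16, and retro-aldol fragmentation would then return aldehyde 13. Conjugate addition or retro-Claisen cleavage of the chain may also outrun the slow aldol onto the electron-rich cinnamoyl carbonyl. Fallback: setting out from aldehyde 13, Horner–Wadsworth–Emmons olefination with the sodium salt of diethyl [3,5-bis(methoxymethoxy)benzyl]phosphonate F1 (NaH, THF, 0 °C → rt) should give the E-stilbene with ring D preformed, 1,3-bis(methoxymethoxy)-5-[(E)-2-[3-[(1S)-2-[2,4-bis(methoxymethoxy)phenyl]-1-[3-methoxy-4-(methoxymethoxy)phenyl]ethyl]-5-methoxy-4-(methoxymethoxy)phenyl]ethenyl]benzene F2. Acid methanolysis under the conditions of step 10 removes all six MOM groups, and the sequence comes back to the route at 18.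

2. Step 6 (stereoretentive arylation). Transmetalation of the hindered benzylic boronic ester onto an ortho-alkoxy arylpalladium may be slow, so that β-hydride elimination to a stilbene, protodeboronation or partial loss of stereochemical fidelity takes over. The fallback is a lithiation–borylation and protodeboronation sequence that sets out from 4, 5 and 2. Step 3 is run with the antipodal ligand to give the (R)-boronic ester, 2-[(1R)-2-[2,4-bis(methoxymethoxy)phenyl]-1-[3-methoxy-4-(methoxymethoxy)phenyl]ethyl]-4,4,5,5-tetramethyl-1,3,2-dioxaborolane F3. Oxidation with retention (NaBO3·4H2O, THF/H2O) gives (1R)-2-[2,4-bis(methoxymethoxy)phenyl]-1-[3-methoxy-4-(methoxymethoxy)phenyl]ethanol F4, and i-Pr2NCOCl with Et3N in refluxing CH2Cl2 converts it into (1R)-2-[2,4-bis(methoxymethoxy)phenyl]-1-[3-methoxy-4-(methoxymethoxy)phenyl]ethyl N,N-diisopropylcarbamate F5. Separately, iodide 11 is turned by iodine–magnesium exchange (i-PrMgCl·LiCl, THF, −20 °C) and quenching with 2-isopropoxy-4,4,5,5-tetramethyl-1,3,2-dioxaborolane into the ring B pinacol boronic ester 2-[5-(1,3-dioxolan-2-yl)-3-methoxy-2-(methoxymethoxy)phenyl]-4,4,5,5-tetramethyl-1,3,2-dioxaborolane F6. Lithiation of F5 (s-BuLi, Et2O, −78 °C, retention), addition of F6 (retention) and warming with MgBr2/MeOH should cause 1,2-migration of the ring B aryl group with inversion at carbon, giving the tertiary boronic ester 2-[(1S)-2-[2,4-bis(methoxymethoxy)phenyl]-1-[5-(1,3-dioxolan-2-yl)-3-methoxy-2-(methoxymethoxy)phenyl]-1-[3-methoxy-4-(methoxymethoxy)phenyl]ethyl]-4,4,5,5-tetramethyl-1,3,2-dioxaborolane F7. Protodeboronation with retention (CsF, H2O, 1,4-dioxane, 45 °C) comes back to the route at 12.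

3. Step 3 (conjunctive coupling). Oxidative addition and alkene binding of the electron-rich, ortho-alkoxy bromide 2 may be slow, which would allow direct aryl–aryl coupling of the ate complex or poor facial selectivity at C1. The fallback sets out from 4 and 5. Suzuki–Miyaura vinylation (Pd(PPh3)4, K2CO3, 1,4-dioxane/H2O, 90 °C) gives 2-methoxy-1-(methoxymethoxy)-4-vinylbenzene F8. Enantioselective rhodium-catalysed diboration (B2pin2, Rh(OAc)2(H2O)[2,6-bis(4-isopropyl-2-oxazolin-2-yl)phenyl] in the antipode that gives the S product, NaOt-Bu cat., THF, 60 °C) gives 2,2'-[(1S)-1-[3-methoxy-4-(methoxymethoxy)phenyl]ethane-1,2-diyl]bis(4,4,5,5-tetramethyl-1,3,2-dioxaborolane) F9. Chemoselective Suzuki–Miyaura coupling of the primary C–B bond with bromide 2 (Pd(OAc)2, RuPhos, KOH, THF/H2O, 70 °C) leaves the benzylic boronic ester in place and comes back to the route at 8.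

**Further compounds**

F1 | step 9 | diethyl [3,5-bis(methoxymethoxy)benzyl]phosphonate | CCOP(=O)(Cc1cc(OCOC)cc(OCOC)c1)OCC
F2 | step 9 | 1,3-bis(methoxymethoxy)-5-[(E)-2-[3-[(1S)-2-[2,4-bis(methoxymethoxy)phenyl]-1-[3-methoxy-4-(methoxymethoxy)phenyl]ethyl]-5-methoxy-4-(methoxymethoxy)phenyl]ethenyl]benzene | COc1cc([C@H](Cc2ccc(OCOC)cc2OCOC)c2cc(/C=C/c3cc(OCOC)cc(OCOC)c3)cc(OC)c2OCOC)ccc1OCOC
F3 | step 6 | 2-[(1R)-2-[2,4-bis(methoxymethoxy)phenyl]-1-[3-methoxy-4-(methoxymethoxy)phenyl]ethyl]-4,4,5,5-tetramethyl-1,3,2-dioxaborolane | COc1cc([C@@H](Cc2ccc(OCOC)cc2OCOC)B2OC(C)(C)C(C)(C)O2)ccc1OCOC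
F4 | step 6 | (1R)-2-[2,4-bis(methoxymethoxy)phenyl]-1-[3-methoxy-4-(methoxymethoxy)phenyl]ethanol | COc1cc([C@@H](Cc2ccc(OCOC)cc2OCOC)O)ccc1OCOC
F5 | step 6 | (1R)-2-[2,4-bis(methoxymethoxy)phenyl]-1-[3-methoxy-4-(methoxymethoxy)phenyl]ethyl N,N-diisopropylcarbamate | COc1cc([C@@H](Cc2ccc(OCOC)cc2OCOC)OC(=O)N(C(C)C)C(C)C)ccc1OCOC
F6 | step 6 | 2-[5-(1,3-dioxolan-2-yl)-3-methoxy-2-(methoxymethoxy)phenyl]-4,4,5,5-tetramethyl-1,3,2-dioxaborolane | COCOc1c(B2OC(C)(C)C(C)(C)O2)cc(C2OCCO2)cc1OC
F7 | step 6 | 2-[(1S)-2-[2,4-bis(methoxymethoxy)phenyl]-1-[5-(1,3-dioxolan-2-yl)-3-methoxy-2-(methoxymethoxy)phenyl]-1-[3-methoxy-4-(methoxymethoxy)phenyl]ethyl]-4,4,5,5-tetramethyl-1,3,2-dioxaborolane | COc1cc([C@](B2OC(C)(C)C(C)(C)O2)(Cc2ccc(OCOC)cc2OCOC)c2cc(C3OCCO3)cc(OC)c2OCOC)ccc1OCOC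
F8 | step 3 | 2-methoxy-1-(methoxymethoxy)-4-vinylbenzene | COCOc1ccc(C=C)cc1OC
F9 | step 3 | 2,2'-[(1S)-1-[3-methoxy-4-(methoxymethoxy)phenyl]ethane-1,2-diyl]bis(4,4,5,5-tetramethyl-1,3,2-dioxaborolane) | COCOc1ccc([C@H](CB2OC(C)(C)C(C)(C)O2)B2OC(C)(C)C(C)(C)O2)cc1OC
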